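The north run stands at 53.7% of its substrate after 30.0 h, having stood at 54.0% at 25.0 h, while the south-west run falls to 8.8%.

| flask | substrate | partner | remark | time |
|---|---|---|---|---|
| south-west | 0.11 M | 1.2 M | run made earlier |  |
| north | 2.2 M | 1.2 M | run made earlier |  |
| summer | 1.2 M | 1.20 M |  | 2.5 d |
| autumn | 0.80 M | 1.20 M |  | 2.5 d |
| noon | 0.20 M | 1.20 M |  | 2.5 d |
| spring | 2.5 M | 1.20 M |  | 2.5 d |

| run | time / h | product / % | substrate / % |
|---|---|---|---|
| south-west | 2.50 | 0 | 75.7 |
| south-west | 4.00 | 0.8 | 63.7 |
| south-west | 6.00 | 2.4 | 53.1 |
| south-west | 8.00 | 4.5 | 43.3 |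
| south-west | 12.0 | 8.2 | 31.0 |
| south-west | 20.0 | 15.2 | 16.5 |
| south-west | 30.0 | 22.3 | 8.8 |
| north | 1.50 | 0.4 | 86.5 |
| north | 5.00 | 0.4 | 70.8 |
| north | 8.00 | 1.2 | 64.1 |
| north | 12.0 | 2.6 | 59.7 |
| north | 20.0 | 3.1 | 56.4 |
| north | 25.0 | 1.6 | 54.0 |
| north | 30.0 | 1.3 | 53.7 |

(standard deviation of a reading: 0.5 percentage points)

1. the flasks by amount of product, in percent of the substrate charged, highest first, at 2.5 d (summer / autumn / noon / spring)
2. the amount of product, in percent of the substrate charged of the flask you put first, at 2.5 d
3. the amount of product, in percent of the substrate charged of the flask you put last, at 2.5 d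

- a reading or a percentage of product counts all its forms, free or not

1. In the south-west run the partner charge is far above the substrate charge. So I treat the substrate loss there as roughly pseudo-first-order. Its last reading gives a half-life of 8.56 h. The asked time is 7.01 such half-lives, provided c(partner) stays near its charge.

2. So I read the north stall as a shortage of partner, not of time. This is my assumption. The north run lost 1.02 M of substrate against 1.2 M of partner. That gives the partner price, the partner charge spent per substrate lost: 1.18.

3. I define spare partner as c(partner) minus the price times c(substrate), both as charged. Noon has 0.964 M, autumn 0.258 M, summer −0.214 M and spring −1.75 M. A negative value marks partner as the limiting reagent by this count.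

4. Product stands at 22.3% in the south-west run, with 1.07 M spare, and at 1.3% in the north run at the same time. So I rank the flasks by spare partner: noon first, then autumn, summer and spring.

5. The south-west run made 24.5% product per substrate lost. I expect noon somewhat above that, given its longer time, and spring near the north figure.

The forecast gives noon > autumn > summer > spring, 38% and 1%, holding that “the percentage yield falls as substrate charge rises”; its top stands above the south-west figure.

The flasks give noon > autumn > summer > spring: noon 28.4%, autumn 12.7%, summer 5.78%, spring 0.555%.

    substrate + partner → intermediate A (k = 0.0310 M⁻¹ h⁻¹)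
    partner + intermediate A ⇌ intermediate B (K = 0.650 M⁻¹, k = 0.900 M⁻¹ h⁻¹)
    substrate + partner ⇌ intermediate C (K = 2.30 M⁻¹, k = 0.0670 M⁻¹ h⁻¹)
    intermediate C → intermediate D (k = 0.0590 h⁻¹)
    partner + intermediate D ⇌ product (K = 1.70 M⁻¹, k = 0.350 M⁻¹ h⁻¹)
    intermediate C → intermediate A (k = 0.0110 h⁻¹)
    intermediate B → decomposed reagent (k = 0.0510 h⁻¹)
    crystals ⇌ product, rate k8*(cs8 - [product]) while solid is left; crystals form when [product] > cs8 (solubility = 0.560 M, k = 6.70 h⁻¹)

Now I take noon's substrate charge with 0.30 M of partner. The same price leaves a spare of 0.0644 M. That is less than noon's and less than autumn's. It is more than summer's. So I expect product near those two flasks, not near noon. This neighbouring flask gives 5.57% of product at 2.50 d, close to summer's 5.78%, and substrate is its largest share at 38.1%.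

All runs were computed with constants of no real substance; scatter was added.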